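All runs are simulated for substances that don't exist; scatter was added.

One percent of the charge of both substrates is 20.0 turnovers of the free catalyst. The meeting on this flask agreed to count in that unit and in equivalents of reagent per charge of substrate: beta has 1.00, theta 1.50 and the flask 2.00.

| flask | left-handed substrate | right-handed substrate | reagent | free catalyst | racemization catalyst | remark | time |
|---|---|---|---|---|---|---|---|
| beta | 0.050 M | 0.050 M | 0.10 M | 50 µM | 0.50 mM | run made earlier |  |
| theta | 0.050 M | 0.050 M | 0.15 M | 50 µM | 0.50 mM | run made earlier |  |
| flask | 0.050 M | 0.050 M | 0.200 M | 50 µM | 0.50 mM |  | 8.0 min |

| run | time / min | left-handed product / % | right-handed product / % |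
|---|---|---|---|
| beta | 1.00 | 6.4 | 0.3 |
| beta | 2.00 | 10.4 | 0.4 |
| beta | 3.00 | 14.2 | 1.7 |
| beta | 4.00 | 18.1 | 0.7 |
| beta | 5.00 | 21.1 | 1.4 |
| beta | 6.00 | 24.6 | 1.6 |
| theta | 0.500 | 5.1 | 0 |
| theta | 0.833 | 9.3 | 0.2 |
| theta | 1.33 | 11.7 | 0.1 |
| theta | 2.00 | 15.8 | 0.6 |
| theta | 3.00 | 21.4 | 1.5 |
| theta | 4.00 | 25.7 | 0.9 |
| theta | 6.00 | 34.7 | 1.3 |

(standard deviation of a reading: 0.5 percentage points)

* left-handed product and right-handed product together, in percent of the left-handed substrate and right-handed substrate charged together, at 8.0 min
* excess of left-handed product over right-handed product in the product at 8.0 min
* whether the exchange between left-handed substrate and right-handed substrate keeps pace with the reaction: how far the product's excess at 8.0 min gets from its value without exchange to its value with instant exchange (above 80% keeps pace, below 20% hardly takes part, else lags behind)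

- free catalyst is single-handed; left-handed substrate and right-handed substrate are mirror images of each other, charged as a racemate, each of them at the stated concentration
- reactions considered so far: reagent + free catalyst + left-handed substrate -> free catalyst + left-handed product; reagent + free catalyst + right-handed substrate -> free catalyst + right-handed product; left-handed substrate + racemization catalyst <-> right-handed substrate + racemization catalyst; 2 free catalyst <-> resting dimer
- an excess is below zero if the other one leads

The first speaker proposed a clock. It is the logarithm of reagent left over substrate left, relative to its starting value, divided by the excess of reagent over one equivalent; at equal charges it becomes converted over unconverted. She argued that if each turnover takes reagent and substrate together, and the two substrates stay equal, the clock should run at one speed in beta and theta. At 2.00 min it reads 0.121 in beta and 0.127 in theta. At 6.00 min it reads 0.355 and 0.344. The slope of the means she called the late pace 0.0564 /min, an apparent second-order rate constant in charge units, which is 113 /min in turnovers.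

A second speaker noted that beta gained more in its first minute than in its second, so the slope starts at 2.00 min.

A third speaker tested the equal substrates. In theta, the gain of left-handed product from 4.00 min to 6.00 min is 0.909 of the gain from 2.00 min to 4.00 min, while unexchanged left-handed substrate shrinks to 0.711 of its amount. The meeting therefore expected exchange to keep pace.

Running the clock on to 8.0 min gives 0.462, which in the flask means 54.0% converted. The excess stayed rough: the last right-handed product readings are 1.6% and 1.3%, against a scatter of 0.5 percentage points.

The forecast said 51%, lower than this, with excess 88% and keeps pace, reasoning “so exchange probably keeps pace”.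

The flask gives 54.3% with excess 86.5%, and the exchange keeps pace, 95% of the way.

    reagent + free catalyst + left-handed substrate → free catalyst + left-handed product (k = 890 /M²/s)
    reagent + free catalyst + right-handed substrate → free catalyst + right-handed product (k = 62.0 /M²/s)
    left-handed substrate + racemization catalyst ⇌ right-handed substrate + racemization catalyst, rate k3*[racemization catalyst]*[left-handed substrate] forward; the back reaction follows from the equilibrium constant (k = 81.0 /M/s)
    2 free catalyst ⇌ resting dimer (K = 38000 /M, k = 560 /M/s)

At 8.00 min the flask holds left-handed substrate at 22.5% and right-handed substrate at 23.2% of the two charged together, an excess of right-handed substrate of 1.49% among what is left. The late pace 0.0564 /min serves again in the neighbour flask with 0.050 M of reagent, 0.500 equivalents, where reagent is the limiting reagent: the clock reads 17.1% converted, and that flask gives 17.4%.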